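Readings and results were generated by integration with made-up constants; scatter was added.

The sum of target and starting material stays at the charge, so a late sample reads one conversion twice, and what to do with the south-east flask at 10 min hangs on that conversion.

all flasks: starting material 37 mM; second substrate 35.1 mM; free enzyme 1.7 µM; added ligand 0.93 µM

| flask | temperature | remark | time |
|---|---|---|---|
| south-east | 37 °C | the very flask that is asked about, followed so far |  |
| north-east | 43 °C | run made earlier |  |
| flask | 37 °C |  | 10 min |

| run | time / min | target / % | starting material / % |
|---|---|---|---|
| south-east | 1.00 | 51 | 53 |
| south-east | 3.00 | 70 | 30 |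
| south-east | 5.00 | 78 | 23 |
| south-east | 8.00 | 79 | 19 |
| north-east | 1.00 | 49 | 50 |
| north-east | 3.00 | 62 | 34 |
| north-east | 5.00 | 66 | 33 |
| north-east | 8.00 | 68 | 35 |

(scatter of a reading: 1.5 percentage points)

- alpha: at 10 min add free enzyme, 100% of the amount charged, then wait 20 min
- theta: at 10 min take out 90% of the target then present, then wait 20 min
- beta: change nothing and wait 20 min more
- epsilon: at 10 min raise the temperature by 20 K, then wait 20 min
- eta: at 10 min add second substrate, 50.0% of the amount charged, then wait 20 min

- target taken out counts as made
- additions bring no volume worth counting

1. target, in percent of the starting material first charged, at 10 min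
2. which option adds most target ("none" when 2 percentage points or less is all one gets) (alpha / theta / beta / epsilon / eta / none)
3. target present, with what was taken out counted in, in percent of the starting material first charged, after beta
4. target present, with what was taken out counted in, in percent of the starting material first charged, after epsilon

At 8.00 min the two south-east readings sum to 98.0%, and taken together they put the target at 80.0%. The last step of the target reading, 1 percentage point, is smaller than the scatter of one reading, so this reckoning commits to that figure at 10 min and expects little from waiting.

That plateau is 29.6 mM of target, less than c(second substrate) of 35.1 mM, so the south-east flask has stopped with reagent still in it. Hence the quantity to carry is the turnover number, the target made per free enzyme charged before the catalyst stops working 17400. The turnover number is a reading at these charges, and this reckoning sets its product with c(free enzyme), 29.6 mM by definition, beside c(second substrate), the limiting reagent of the two charges.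

The south-east plateau lies below c(second substrate), so this reckoning does not rank extra second substrate first, though it does not write it off. Heat looks poor, since the north-east run at 43 °C reads a turnover number of 14500, lower than 17400. A second charge of free enzyme, if it turned over as the first did, would bring 29.6 mM against a room under the second substrate of 15 points, so the next run should add free enzyme, expecting a gain inside that room.

The forecast gives 80%, 82% after beta and 80.5% after epsilon, and chooses alpha, holding that “Enzyme death fits better”.

The flask gives 80.8% at 10 min, 81.6% after beta and 80.9% after epsilon, and alpha adds the most, 10 points. At 10.0 min spent catalyst stands at 95.1% of the catalyst charged, with 15% of the second substrate still free. The gain from alpha lies inside the reckoned room. A run in which fresh enzyme brought 2 points or less would have spoken against the turnover number as the reading of this stop.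

    starting material + free enzyme ⇌ first complex (K = 120 /M, k = 56000 /M/s, Ea = 25.0 kJ/mol, ΔH = −62.0 kJ/mol)
    first complex ⇌ loaded enzyme + first product (K = 0.0180 M, k = 19000 /s, Ea = 43.0 kJ/mol, ΔH = −28.0 kJ/mol)
    second substrate + loaded enzyme ⇌ second complex (K = 28.0 /M, k = 2.30 × 10⁵ /M/s, Ea = 15.0 kJ/mol, ΔH = −34.0 kJ/mol)
    first complex → spent catalyst (k = 0.0170 /s, Ea = 95.0 kJ/mol)
    free enzyme + added ligand ⇌ idle complex, settled at all times (K = 2.30 × 10⁵ /M, ΔH = −40.0 kJ/mol)
    second complex → free enzyme + target (k = 870 /s, Ea = 61.0 kJ/mol)
    free enzyme → unfolded enzyme (k = 8.10 × 10⁻⁵ /s, Ea = 193 kJ/mol)
    (constants at 37 °C)

A neighbour flask is charged with 150 mM of starting material and the same free enzyme, and the turnover number of the south-east flask, held unchanged, gives it 19.7%. The computed neighbour flask reaches 20.1%, with 14% of its second substrate left.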